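## The problem

The target 31 is a tetralin. Ring B carries the side chain at C1 and a methyl at C4; aromatic ring A carries hydroxyls at C5 and C6, a carboxyl at C7 and hydrogen at C8. The chain carbon on C1 is C11, which bears C20H2OAc; C15 bears a methyl and C16H2OAc. These atom labels are kept for every intermediate.

The four stereocentres are poorly placed to help each other. C1 (S) and C4 (R) face each other across ring B with two methylenes between them. C11 (S) is vicinal to C1. C15 (R) is insulated by three methylenes. Only the C1/C11 pair can be set by mutual control, so C4 and C15 must come from the chiral pool or an auxiliary and be carried through.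

Ring A is a 2,3-dihydroxybenzoic acid fused at C4a/C8a. A free catechol next to a salicylic acid is prone to oxidation and is best made last.

The two primary acetates forbid hydride, organometallic and alkoxide reagents once they are in place. They also cannot be put on selectively after the phenols and the acid exist.

The enabling feature is that the C5 hydroxyl sits directly beside fusion carbon C4a. The atoms O–C8a–C8–C7–C6 then map onto a furan and C4a–C5 onto a terminal alkyne. Rings A and B can therefore both be closed from an open chain in which C1 and C4 are ordinary sp3 carbons.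

## Retrosynthesis

**C7 carboxyl and C6 hydroxyl (31 ⇒ 30 ⇒ 28 ⇒ 26).** The C7–CO2H bond is cut to a formyl group (aldehyde 30), the formyl is removed (catechol 28), and the C6–O bond is cut (phenol 26). Both positions lie ortho to a phenolic oxygen, so each can be reached by an ortho-directed reaction without protecting groups. Carrying a preformed catechol or carboxyl through the synthesis would instead need aryl ethers or esters whose removal clashes with the acetates. The forward steps must be neutral or weakly acidic or basic: 2-iodoxybenzoic acid, a magnesium phenoxide formylation and a chlorite oxidation.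

**Rings A and B (26 ⇒ 23).** The C4a–C8a and C5–C6 bonds are cut and the phenol oxygen is returned to a furan, giving acyclic furyl alkyne 23. Cuts at C4–C4a or C3–C4 would need a preformed, fully substituted arene and would create C4 during ring closure. This cut removes both rings at once and leaves C1 and C4 as spectators. The forward cascade must close ring B in the 6-exo mode on a tether with no heteroatom and must leave the oxygen on C5. A cationic phosphine complex of monovalent gold, high dilution and the branching at C1 and C4 are chosen to help the closure.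

**Acetates and alkyne (23 ⇒ 22 ⇒ 21 ⇒ 20 ⇒ 19).** The acetates are cut back to diol 22 and its bis-silyl ether 21, because the alkyne is made under methanolic carbonate, which acetates do not survive. The C4a≡C5 bond is cut to aldehyde 20 (one-carbon homologation). Aldehyde 20 comes from the primary triethylsilyl ether of 19 by direct oxidation, which saves a deprotection step.

**Saturation and C20 (19 ⇒ 18 ⇒ 17 ⇒ 16).** The C2–C3 and C13–C14 single bonds are traced to the two isolated alkenes of 18, reduced together by diimide so the furan is not touched. The C20 oxygen is traced through alcohol 17 to the carboxyl of acid 16.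

**C1–C11 bond (16 ⇒ 13 ⇒ 6 + 12).** The bond between the two adjacent stereocentres is cut by an Ireland–Claisen transform, giving allylic ester 13, made from alcohol 6 and acid 12. Alkylating a C11 enolate with an unactivated iodide or adding a furyl nucleophile in conjugate fashion would set the two centres in separate, weaker steps. Here one carbinol centre in 6 fixes C1 by chirality transfer and the enolate geometry fixes C11. The forward reaction needs the enolate with C12 cis to the allylic oxygen and a chair transition state.

**Allylic alcohol (6 ⇒ 5 ⇒ 4 ⇒ 1 + 2).** The bond between the carbinol carbon (future C3) and C4 is cut by a syn-aldol transform to imide 1 and enal 2, by way of diol 5 and adduct 4. One auxiliary sets the controlling carbinol and the C4 methyl centre together.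

**Side-chain acid (12 ⇒ 9 + 10; 9 ⇒ 8 ⇒ 7).** The C13=C14 bond is cut by a Wittig transform to aldehyde 9 and phosphonium salt 10. Aldehyde 9 comes from ester 7 through silyl ether 8, so C15 is taken from the chiral pool.

## Roads not taken

**Alternative 1:** Ring B is cut at C2–C3 and traced to a seven-membered benzo-fused sulfone A2. In the forward step a halogenative Ramberg–Bäcklund reaction (KOH on Al2O3, CBr2F2) expels SO2 and contracts the ring to the 1,4-dihydronaphthalene A1, which is then hydrogenated.

- Merits: both ring-A oxygens are in place from the start, and the contraction is reliable for six-membered cycloalkenes. In this respect it is better than the chosen plan, which must oxidise C6 late.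
- Weak points: in A1 the hydrogens at C1 and C4 are both benzylic and allylic. On basic alumina the alkene can migrate into conjugation or the ring can aromatise, which would erase both stereocentres. A2 needs C1 and C4 set on a crowded arene before two C–S bonds are made. The aryl methyl ethers must finally be cleaved beside the acetates, and the C7 carboxyl is still missing.
- What the chosen plan sets against it: a neutral ring-forming step that cannot touch C1 or C4, and no ether cleavage at the end.

**Alternative 2:** Ring A is cut at C4a–C5 and traced to a dienyl half-ester A4, made by Stobbe condensation of a chiral-pool ring-B cyclohexenecarbaldehyde with a succinate diester. In the forward step, heating with Ac2O and NaOAc closes ring A as the C5 acetate A3 and acetylates the side chain in the same flask.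

- Merits: the C7 carboxyl arrives at the right oxidation level as a benzyl ester that hydrogenolysis removes without harming the acetates. Here it is clearly better than the chosen plan, which needs formylation and oxidation.
- Weak points: A3 has no C6 oxygen. It would have to be placed between the C5 oxygen and the C7 ester on a deactivated ring, where ortho-oxidation is poor. Hot acetate can move the ring-B double bond and epimerise C4 or C1. Attaching the side chain with the right C1/C11 configuration to a preformed ring is a separate problem.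
- What the chosen plan sets against it: a free ortho position beside an activating phenol, so that C6 and then C7 follow by directed chemistry, and one rearrangement that sets C1 and C11 together.

**Alternative 3:** Ring B is cut at C3–C4 and traced to the ortho-vinyl aryl bromide A6. In the forward step a copper hydride generated from Cu(OAc)2, DTBM-SEGPHOS and a hydrosilane (monovalent copper) adds to the vinyl group, and the benzylic copper at C4 displaces the bromide at C3 to give tetralin A5.

- Merits: C4 is set by the catalyst in the ring closure, with no epimerisable α-methyl aldehyde on the way, and the closure is an ordinary six-membered substitution. In both respects it is better than the chosen plan.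
- Weak points: A6 is a 1,2,3,4-tetrasubstituted styrene that is laborious to build. The catalyst may be mismatched with the existing C1 centre. The C7 carboxyl is still missing, and two aryl methyl ethers must be cleaved beside the acetates.
- What the chosen plan sets against it: C4 comes from an auxiliary-controlled aldol and is kept by a mild homologation, the arene is built with its oxygen where it is needed, and no ether cleavage is required.

Key step: step 16

Remark: compounds 1, 2 (as the E isomer), 7 and 10 are taken as catalogue materials.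

## Route

**Step 1**
Reactants: 1 (R)-4-benzyl-3-propionyloxazolidin-2-one; 2 (E)-3-(furan-2-yl)prop-2-enal
Product: 4 (R)-4-benzyl-3-[(2R,3S,4E)-5-(furan-2-yl)-3-hydroxy-2-methylpent-4-enoyl]oxazolidin-2-one, via dibutylboron Z-enolate 3 (not isolated)
Conditions: Bu2BOTf, i-Pr2NEt, CH2Cl2, 0 °C; then 2, −78 → 0 °C; pH 7 buffer, MeOH, H2O2, 0 °C
Reagents that add atoms: none
Why: Evans syn-aldol reaction: Z-enolate 3 adds through a Zimmerman–Traxler chair on the face away from the benzyl group, so the auxiliary sets the 2R centre (future C4) and the 3S carbinol together in a syn relation; conjugated enals are standard acceptors and the furan tolerates the buffered peroxide work-up.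

**Step 2**
Reactants: 4
Product: 5 (2S,3S,4E)-5-(furan-2-yl)-2-methylpent-4-ene-1,3-diol
Conditions: LiBH4, MeOH (1 equiv), THF, 0 °C
Reagents that add atoms: none
Why: Reductive cleavage of the N-acyl oxazolidinone gives the primary alcohol without touching either stereocentre and frees the auxiliary for recovery.

**Step 3**
Reactants: 5
Product: 6 (1E,3S,4S)-1-(furan-2-yl)-4-methyl-5-(triethylsilyloxy)pent-1-en-3-ol
Conditions: Et3SiCl (1.05 equiv), imidazole, CH2Cl2, −78 → −40 °C
Reagents that add atoms: chlorotriethylsilane, CC[Si](Cl)(CC)CC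
Why: Silylation at low temperature is selective for the primary hydroxyl over the hindered secondary allylic one; the triethylsilyl group is chosen because it can later be oxidised off directly.

**Step 4**
Reactants: 7 methyl (S)-3-hydroxy-2-methylpropanoate
Product: 8 methyl (S)-3-(tert-butyldimethylsilyloxy)-2-methylpropanoate
Conditions: t-BuMe2SiCl, imidazole, CH2Cl2, 23 °C
Reagents that add atoms: tert-butylchlorodimethylsilane, CC(C)(C)[Si](C)(C)Cl
Why: Standard silyl ether formation; the stereocentre (future C15) is not involved.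

**Step 5**
Reactants: 8
Product: 9 (S)-3-(tert-butyldimethylsilyloxy)-2-methylpropanal
Conditions: i-Bu2AlH (1.1 equiv), CH2Cl2, −78 °C; aqueous potassium sodium tartrate
Reagents that add atoms: none
Why: Partial ester reduction stops at the aluminium hemiacetal at −78 °C and releases the aldehyde on work-up; the α-stereocentre should survive if the aldehyde is used at once.

**Step 6**
Reactants: 9; 10 (3-carboxypropyl)triphenylphosphonium bromide
Product: 12 (4Z,6R)-7-(tert-butyldimethylsilyloxy)-6-methylhept-4-enoic acid, via phosphorus ylide 11 (not isolated)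
Conditions: 10, NaN(SiMe3)2 (2.1 equiv), THF, 0 °C; then 9, −78 → 23 °C; aqueous citric acid
Reagents that add atoms: none
Why: Wittig olefination with the non-stabilised ylide 11 joins C13 to C14; the Z geometry does not matter because the alkene is reduced in step 11, and addition at −78 °C protects the α-stereocentre of 9.

**Step 7**
Reactants: 6; 12
Product: 13 (1E,3S,4S)-1-(furan-2-yl)-4-methyl-5-(triethylsilyloxy)pent-1-en-3-yl (4Z,6R)-7-(tert-butyldimethylsilyloxy)-6-methylhept-4-enoate
Conditions: N-(3-dimethylaminopropyl)-N′-ethylcarbodiimide hydrochloride, DMAP, CH2Cl2, 0 → 23 °C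
Reagents that add atoms: none
Why: Carbodiimide esterification with DMAP catalysis (Steglich type) acylates the secondary allylic alcohol under neutral conditions that do not ionise the furyl-allylic C–O bond.

**Step 8**
Reactants: 13
Product: 16 (2S,3S,4E,6R)-2-[(2Z,4R)-5-(tert-butyldimethylsilyloxy)-4-methylpent-2-en-1-yl]-3-(furan-2-yl)-6-methyl-7-(triethylsilyloxy)hept-4-enoic acid, via silyl ketene acetal 14 (not isolated), via trimethylsilyl ester 15 (not isolated)
Conditions: LiN(i-Pr)2, THF, −78 °C; Me3SiCl, Et3N, −78 → 23 °C, then 50 °C; 5% aqueous citric acid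
Reagents that add atoms: none
Why: Ireland–Claisen rearrangement: kinetic deprotonation in THF without a polar additive gives the enolate with C12 cis to the allylic oxygen, trapped as 14. The [3,3] shift through a chair with the CH(CH3)CH2OSiEt3 group equatorial forms the C1–C11 bond on the face from which the C–O bond leaves, so the 3S carbinol becomes 1S and the enolate geometry gives 11S. The new alkene is E and is reduced in step 11.

**Step 9**
Reactants: 16
Product: 17 (2S,3S,4E,6R)-2-[(2Z,4R)-5-(tert-butyldimethylsilyloxy)-4-methylpent-2-en-1-yl]-3-(furan-2-yl)-6-methyl-7-(triethylsilyloxy)hept-4-en-1-ol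
Conditions: LiAlH4, Et2O, 0 → 23 °C
Reagents that add atoms: none
Why: Hydride reduction of the carboxylic acid gives the C20 primary alcohol; silyl ethers, furan and isolated alkenes are inert.

**Step 10**
Reactants: 17
Product: 18 (2S,3S,4E,6R)-1-(tert-butyldimethylsilyloxy)-2-[(2Z,4R)-5-(tert-butyldimethylsilyloxy)-4-methylpent-2-en-1-yl]-3-(furan-2-yl)-6-methyl-7-(triethylsilyloxy)hept-4-ene
Conditions: t-BuMe2SiCl, imidazole, DMF, 23 °C
Reagents that add atoms: tert-butylchlorodimethylsilane, CC(C)(C)[Si](C)(C)Cl
Why: Standard silylation; both side-chain oxygens now carry the same group and can be freed together in step 14.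

**Step 11**
Reactants: 18
Product: 19 2-[(2R,5S,6S,10R)-11-(tert-butyldimethylsilyloxy)-6-[(tert-butyldimethylsilyloxy)methyl]-2,10-dimethyl-1-(triethylsilyloxy)undecan-5-yl]furan
Conditions: 2-nitrobenzenesulfonohydrazide (excess), Et3N, CH2Cl2, 23 °C
Reagents that add atoms: none
Why: Diimide reduction: diimide released from the hydrazide transfers two hydrogens in a concerted way to unhindered disubstituted alkenes, so both C2=C3 and C13=C14 are saturated while the furan and silyl ethers are left alone; no stereocentre is formed.

**Step 12**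
Reactants: 19
Product: 20 (2R,5S,6S,10R)-11-(tert-butyldimethylsilyloxy)-6-[(tert-butyldimethylsilyloxy)methyl]-5-(furan-2-yl)-2,10-dimethylundecanal
Conditions: (COCl)2, DMSO, CH2Cl2, −78 → −30 °C; Et3N, −78 → 0 °C
Reagents that add atoms: none
Why: Direct Swern oxidation of a primary triethylsilyl ether: the activated sulfonium cleaves the most labile Si–O bond and the alkoxysulfonium collapses to the aldehyde, while primary tert-butyldimethylsilyl ethers persist.

**Step 13**
Reactants: 20
Product: 21 2-[(3R,6S,7S,11R)-12-(tert-butyldimethylsilyloxy)-7-[(tert-butyldimethylsilyloxy)methyl]-3,11-dimethyldodec-1-yn-6-yl]furan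
Conditions: dimethyl (1-diazo-2-oxopropyl)phosphonate, K2CO3, MeOH, 0 → 23 °C
Reagents that add atoms: dimethyl (1-diazo-2-oxopropyl)phosphonate, COP(=O)(OC)C(=[N+]=[N-])C(C)=O
Why: Ohira–Bestmann (Seyferth–Gilbert) homologation adds C5 and turns the aldehyde into the terminal alkyne; the mild carbonate base at 0 °C should preserve the α-methyl stereocentre C4.

**Step 14**
Reactants: 21
Product: 22 (2R,6S)-6-[(1S,4R)-1-(furan-2-yl)-4-methylhex-5-yn-1-yl]-2-methylheptane-1,7-diol
Conditions: Bu4NF, THF, 23 °C
Reagents that add atoms: none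
Why: Fluoride cleaves both silyl ethers; the terminal alkyne and the furan are unaffected.

**Step 15**
Reactants: 22
Product: 23 (2R,6S)-6-[(1S,4R)-1-(furan-2-yl)-4-methylhex-5-yn-1-yl]-2-methylheptane-1,7-diyl diacetate
Conditions: Ac2O, pyridine, DMAP (cat.), CH2Cl2, 23 °C
Reagents that add atoms: acetic anhydride, CC(=O)OC(C)=O
Why: DMAP-catalysed acetylation of the two primary alcohols installs the acetates of the target before any phenol exists, which avoids later O-selectivity problems.

**Step 16**
Reactants: 23
Product: 26 (2R,6S)-6-[(1S,4R)-5-hydroxy-4-methyl-1,2,3,4-tetrahydronaphthalen-1-yl]-2-methylheptane-1,7-diyl diacetate, via oxepine 24 (not isolated), via arene oxide 25 (not isolated)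
Conditions: Ph3PAuNTf2 (5 mol %), CH2Cl2 (0.02 M), 23 °C
Reagents that add atoms: none
Why: Cationic monovalent gold binds the terminal alkyne of 23, and the furan C8a=C8 π bond attacks the internal carbon C4a in the 6-exo-dig mode, closing ring B as a cyclopropyl gold carbenoid. Cleavage of the C8a–O bond with opening of the cyclopropane unravels the furan to a Z-dienal whose C5 is a gold carbene; the aldehyde oxygen adds to C5 and loss of gold gives oxepine 24. Ring A closes by thermal disrotatory 6π electrocyclisation of 24 (C5–C6 bond) to arene oxide 25, which opens at the C6–O bond and aromatises by hydride shift and tautomerisation, leaving the oxygen on C5. The closest known reaction type is the gold- and platinum-catalysed intramolecular furan–alkyne phenol synthesis, which includes carbocyclic six-membered tethers. No stereocentre is created: C1 and C4 are sp3 tether carbons that never become planar, and the two epoxide carbons of 25 are erased on aromatisation. The step needs exo rather than endo attack and the C5 rather than the C6 phenol; the terminal alkyne directs attack to its internal carbon, the four-carbon tether allows only the six-membered closure, and these arene oxides are known to break the bond to the former furan carbon. Branching at C1 and C4 favours the folded rotamer, and the acetates are inert to the π-acid.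

**Step 17**
Reactants: 26
Product: 28 (2R,6S)-6-[(1S,4R)-5,6-dihydroxy-4-methyl-1,2,3,4-tetrahydronaphthalen-1-yl]-2-methylheptane-1,7-diyl diacetate, via ortho-quinone 27 (not isolated)
Conditions: 2-iodoxybenzoic acid (1.2 equiv), DMF, 23 °C; then aqueous Na2S2O4
Reagents that add atoms: 2-iodoxybenzoic acid (IBX), O=C1OI(=O)(O)c2ccccc12
Why: Ortho-oxygenation of phenols by 2-iodoxybenzoic acid: the phenol binds to iodine and oxygen is delivered to the only free ortho carbon (C6), giving ortho-quinone 27, which dithionite reduces in the same flask; the neutral conditions spare the acetates.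

**Step 18**
Reactants: 28
Product: 30 (2R,6S)-6-[(1S,4R)-7-formyl-5,6-dihydroxy-4-methyl-1,2,3,4-tetrahydronaphthalen-1-yl]-2-methylheptane-1,7-diyl diacetate, via hydroxymethyl catechol 29 (not isolated)
Conditions: MgCl2, Et3N, (CH2O)n, THF, 65 °C; 1 M HCl work-up
Reagents that add atoms: formaldehyde (as paraformaldehyde), C=O
Why: Magnesium-mediated ortho-formylation (Casnati–Skattebøl): the magnesium phenoxide at C6 delivers formaldehyde to C7 through a six-membered transition state, and the benzylic alkoxide 29 is oxidised by a second formaldehyde; the reaction is ortho-specific, so C8 is not attacked.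

**Step 19**
Reactants: 30
Product: 31 (5R,8S)-8-[(2S,6R)-1,7-diacetoxy-6-methylheptan-2-yl]-3,4-dihydroxy-5-methyl-5,6,7,8-tetrahydronaphthalene-2-carboxylic acid (CNP0245723.1)
Conditions: NaClO2, NaH2PO4, NH2SO3H, dioxane–H2O, 0 °C
Reagents that add atoms: sodium chlorite, [Na+].[O-]Cl=O
Why: Lindgren–Pinnick oxidation: chlorous acid oxidises the aldehyde to the acid and sulfamic acid destroys the hypochlorite by-product before it can attack the electron-rich ring; the acidic, non-nucleophilic medium leaves the acetates intact.

## Compound list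

1 | (R)-4-benzyl-3-propionyloxazolidin-2-one | CCC(=O)N1[C@H](Cc2ccccc2)COC1=O | starting material
2 | (E)-3-(furan-2-yl)prop-2-enal | O=C/C=C/c1ccco1 | starting material
3 | (R)-4-benzyl-3-[(Z)-1-(dibutylboranyloxy)prop-1-en-1-yl]oxazolidin-2-one (boron enolate of 1) | CCCCB(CCCC)O/C(=C\C)N1[C@H](Cc2ccccc2)COC1=O | intermediate
4 | (R)-4-benzyl-3-[(2R,3S,4E)-5-(furan-2-yl)-3-hydroxy-2-methylpent-4-enoyl]oxazolidin-2-one | O=C([C@H](C)[C@@H](O)/C=C/c1ccco1)N1[C@H](Cc2ccccc2)COC1=O | intermediate
5 | (2S,3S,4E)-5-(furan-2-yl)-2-methylpent-4-ene-1,3-diol | OC[C@H](C)[C@@H](O)/C=C/c1ccco1 | intermediate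
6 | (1E,3S,4S)-1-(furan-2-yl)-4-methyl-5-(triethylsilyloxy)pent-1-en-3-ol | CC[Si](CC)(CC)OC[C@H](C)[C@@H](O)/C=C/c1ccco1 | intermediate
7 | methyl (S)-3-hydroxy-2-methylpropanoate | COC(=O)[C@@H](C)CO | starting material
8 | methyl (S)-3-(tert-butyldimethylsilyloxy)-2-methylpropanoate | COC(=O)[C@@H](C)CO[Si](C)(C)C(C)(C)C | intermediate
9 | (S)-3-(tert-butyldimethylsilyloxy)-2-methylpropanal | O=C[C@@H](C)CO[Si](C)(C)C(C)(C)C | intermediate
10 | (3-carboxypropyl)triphenylphosphonium bromide | OC(=O)CCC[P+](c1ccccc1)(c1ccccc1)c1ccccc1.[Br-] | starting material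
11 | sodium 4-(triphenylphosphoranylidene)butanoate (ylide of 10) | [Na+].[O-]C(=O)CCC=P(c1ccccc1)(c1ccccc1)c1ccccc1 | intermediate
12 | (4Z,6R)-7-(tert-butyldimethylsilyloxy)-6-methylhept-4-enoic acid | OC(=O)CC/C=C\[C@@H](C)CO[Si](C)(C)C(C)(C)C | intermediate
13 | (1E,3S,4S)-1-(furan-2-yl)-4-methyl-5-(triethylsilyloxy)pent-1-en-3-yl (4Z,6R)-7-(tert-butyldimethylsilyloxy)-6-methylhept-4-enoate | CC(C)(C)[Si](C)(C)OC[C@H](C)/C=C\CCC(=O)O[C@@H](/C=C/c1ccco1)[C@@H](C)CO[Si](CC)(CC)CC | intermediate
14 | E-configured O-trimethylsilyl ketene acetal of ester 13 (C11=C20 double bond, C12 trans to OSiMe3) | CC(C)(C)[Si](C)(C)OC[C@H](C)/C=C\C/C=C(/O[Si](C)(C)C)O[C@@H](/C=C/c1ccco1)[C@@H](C)CO[Si](CC)(CC)CC | intermediate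
15 | trimethylsilyl ester of acid 16 | CC(C)(C)[Si](C)(C)OC[C@H](C)/C=C\C[C@H](C(=O)O[Si](C)(C)C)[C@@H](c1ccco1)/C=C/[C@@H](C)CO[Si](CC)(CC)CC | intermediate
16 | (2S,3S,4E,6R)-2-[(2Z,4R)-5-(tert-butyldimethylsilyloxy)-4-methylpent-2-en-1-yl]-3-(furan-2-yl)-6-methyl-7-(triethylsilyloxy)hept-4-enoic acid | CC(C)(C)[Si](C)(C)OC[C@H](C)/C=C\C[C@H](C(=O)O)[C@@H](c1ccco1)/C=C/[C@@H](C)CO[Si](CC)(CC)CC | intermediate
17 | (2S,3S,4E,6R)-2-[(2Z,4R)-5-(tert-butyldimethylsilyloxy)-4-methylpent-2-en-1-yl]-3-(furan-2-yl)-6-methyl-7-(triethylsilyloxy)hept-4-en-1-ol | CC(C)(C)[Si](C)(C)OC[C@H](C)/C=C\C[C@H](CO)[C@@H](c1ccco1)/C=C/[C@@H](C)CO[Si](CC)(CC)CC | intermediate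
18 | (2S,3S,4E,6R)-1-(tert-butyldimethylsilyloxy)-2-[(2Z,4R)-5-(tert-butyldimethylsilyloxy)-4-methylpent-2-en-1-yl]-3-(furan-2-yl)-6-methyl-7-(triethylsilyloxy)hept-4-ene | CC(C)(C)[Si](C)(C)OC[C@H](C)/C=C\C[C@H](CO[Si](C)(C)C(C)(C)C)[C@@H](c1ccco1)/C=C/[C@@H](C)CO[Si](CC)(CC)CC | intermediate
19 | 2-[(2R,5S,6S,10R)-11-(tert-butyldimethylsilyloxy)-6-[(tert-butyldimethylsilyloxy)methyl]-2,10-dimethyl-1-(triethylsilyloxy)undecan-5-yl]furan | CC(C)(C)[Si](C)(C)OC[C@H](C)CCC[C@H](CO[Si](C)(C)C(C)(C)C)[C@@H](c1ccco1)CC[C@@H](C)CO[Si](CC)(CC)CC | intermediate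
20 | (2R,5S,6S,10R)-11-(tert-butyldimethylsilyloxy)-6-[(tert-butyldimethylsilyloxy)methyl]-5-(furan-2-yl)-2,10-dimethylundecanal | CC(C)(C)[Si](C)(C)OC[C@H](C)CCC[C@H](CO[Si](C)(C)C(C)(C)C)[C@@H](c1ccco1)CC[C@@H](C)C=O | intermediate
21 | 2-[(3R,6S,7S,11R)-12-(tert-butyldimethylsilyloxy)-7-[(tert-butyldimethylsilyloxy)methyl]-3,11-dimethyldodec-1-yn-6-yl]furan | CC(C)(C)[Si](C)(C)OC[C@H](C)CCC[C@H](CO[Si](C)(C)C(C)(C)C)[C@@H](c1ccco1)CC[C@@H](C)C#C | intermediate
22 | (2R,6S)-6-[(1S,4R)-1-(furan-2-yl)-4-methylhex-5-yn-1-yl]-2-methylheptane-1,7-diol | OC[C@H](C)CCC[C@H](CO)[C@@H](c1ccco1)CC[C@@H](C)C#C | intermediate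
23 | (2R,6S)-6-[(1S,4R)-1-(furan-2-yl)-4-methylhex-5-yn-1-yl]-2-methylheptane-1,7-diyl diacetate | CC(=O)OC[C@H](C)CCC[C@H](COC(C)=O)[C@@H](c1ccco1)CC[C@@H](C)C#C | intermediate
24 | (2R,6S)-2-methyl-6-[(6S,9R)-9-methyl-6,7,8,9-tetrahydro-2-benzoxepin-6-yl]heptane-1,7-diyl diacetate (oxepine) | CC(=O)OC[C@H](C)CCC[C@H](COC(C)=O)[C@@H]1CC[C@@H](C)C2=COC=CC=C12 | intermediate
25 | (2R,6S)-6-[(1S,4R)-5,6-epoxy-4-methyl-1,2,3,4,5,6-hexahydronaphthalen-1-yl]-2-methylheptane-1,7-diyl diacetate (arene oxide, epoxide carbons undefined) | CC(=O)OC[C@H](C)CCC[C@H](COC(C)=O)[C@@H]1CC[C@@H](C)C2=C1C=CC3OC23 | intermediate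
26 | (2R,6S)-6-[(1S,4R)-5-hydroxy-4-methyl-1,2,3,4-tetrahydronaphthalen-1-yl]-2-methylheptane-1,7-diyl diacetate | CC(=O)OC[C@H](C)CCC[C@H](COC(C)=O)[C@@H]1CC[C@@H](C)c2c1cccc2O | intermediate
27 | (2R,6S)-6-[(1S,4R)-4-methyl-5,6-dioxo-1,2,3,4,5,6-hexahydronaphthalen-1-yl]-2-methylheptane-1,7-diyl diacetate | CC(=O)OC[C@H](C)CCC[C@H](COC(C)=O)[C@@H]1CC[C@@H](C)C2=C1C=CC(=O)C2=O | intermediate
28 | (2R,6S)-6-[(1S,4R)-5,6-dihydroxy-4-methyl-1,2,3,4-tetrahydronaphthalen-1-yl]-2-methylheptane-1,7-diyl diacetate | CC(=O)OC[C@H](C)CCC[C@H](COC(C)=O)[C@@H]1CC[C@@H](C)c2c1ccc(O)c2O | intermediate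
29 | (2R,6S)-6-[(1S,4R)-5,6-dihydroxy-7-(hydroxymethyl)-4-methyl-1,2,3,4-tetrahydronaphthalen-1-yl]-2-methylheptane-1,7-diyl diacetate (present as its magnesium phenoxide) | CC(=O)OC[C@H](C)CCC[C@H](COC(C)=O)[C@@H]1CC[C@@H](C)c2c1cc(CO)c(O)c2O | intermediate
30 | (2R,6S)-6-[(1S,4R)-7-formyl-5,6-dihydroxy-4-methyl-1,2,3,4-tetrahydronaphthalen-1-yl]-2-methylheptane-1,7-diyl diacetate | CC(=O)OC[C@H](C)CCC[C@H](COC(C)=O)[C@@H]1CC[C@@H](C)c2c1cc(C=O)c(O)c2O | intermediate
31 | (5R,8S)-8-[(2S,6R)-1,7-diacetoxy-6-methylheptan-2-yl]-3,4-dihydroxy-5-methyl-5,6,7,8-tetrahydronaphthalene-2-carboxylic acid | CC(=O)OC[C@H](C)CCC[C@H](COC(C)=O)[C@@H]1CC[C@@H](C)c2c1cc(C(=O)O)c(O)c2O | target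

## Step count and least certain steps

Total: 19 steps. Longest linear sequence: 16 steps (from 7 through steps 4–19, or equally from 1 through steps 1–3 and 7–19).

**Step 16 (key step).** The six-membered closure on a tether with no heteroatom or geminal substituents may be slow, so that catalyst decay, alkyne hydration or intermolecular furan–alkyne reaction overtakes it. Opening of the arene oxide in the other direction is a second risk. The fallback replaces π-acid catalysis by a thermal or Lewis-acid [4+2] reaction that forms the same two bonds. It sets out from 23. Acylation of the terminal alkyne with acetyl chloride (PdCl2(PPh3)2, CuI, Et3N) gives the alkynyl methyl ketone F1. Heating in toluene, or Me2AlCl in CH2Cl2, should bring about the intramolecular furan Diels–Alder reaction to the oxygen-bridged adduct F2 (not isolated). Its bridge opens under the same acid to the 5-acetyl-6-hydroxytetralin F3, with the furan oxygen now on C6. A Dakin-type Baeyer–Villiger oxidation (H2O2, catalytic (PhSe)2, CH2Cl2) turns the acetyl group into the C5 aryl acetate F4. NH4OAc in aqueous methanol removes this aryl acetate selectively and the route is rejoined at catechol 28; step 17 is then not needed.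

**Step 18.** The chelated magnesium catecholate may react slowly, so that the methoxide formed in the reaction begins to cleave the primary acetates, or the reaction may stop at the hydroxymethyl stage. The fallback is a Rieche formylation of 28 (Cl2CHOMe, TiCl4, CH2Cl2, 0 °C). It is an electrophilic substitution directed to C7 by the titanium phenoxide, with no methoxide and no hydride transfer. It goes from 28 directly to 30 and makes no new compound (F0).

**Step 19.** Chlorine species may oxidise the free catechol to a quinone or chlorinate the ring faster than the hydrogen-bonded aldehyde is oxidised. The fallback masks the catechol. From 30, Ac2O and pyridine give the tetraacetate aldehyde F5. Chlorite oxidation (NaClO2, NaH2PO4, 2-methyl-2-butene) then gives the tetraacetate acid F6. NH4OAc in aqueous methanol cleaves only the two aryl acetates and returns to 31.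

**Step 8.** Leakage in enolate geometry, or a competing boat transition state, would erode the C11 configuration, and the C11 epimers may be hard to separate. The fallback changes the enolisation from a lithium amide with silyl trap to a boron ketene acetal. Ester 13 is treated with a chiral 2-bromo-4,5-diphenyl-1,3-bis(arylsulfonyl)-1,3,2-diazaborolidine and a tertiary amine, where the amine–solvent pair fixes the enolate geometry and the reagent reinforces the facial sense. The rearrangement still gives 16 and makes no new compound (F0).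

**Step 12.** Selectivity between the primary triethylsilyl and tert-butyldimethylsilyl ethers may be incomplete, or the activated sulfonium may chlorinate the furan. The fallback separates the two events. From 19, pyridinium p-toluenesulfonate in MeOH at 0 °C removes only the triethylsilyl group to give the primary alcohol F7. Dess–Martin periodinane buffered with NaHCO3 then gives aldehyde 20.

## Further compounds

F1 | step 16 | (2R,6S)-6-[(1S,4R)-1-(furan-2-yl)-4-methyl-7-oxooct-5-yn-1-yl]-2-methylheptane-1,7-diyl diacetate | CC(=O)OC[C@H](C)CCC[C@H](COC(C)=O)[C@@H](c1ccco1)CC[C@@H](C)C#CC(C)=O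
F2 | step 16 | oxygen-bridged Diels–Alder adduct of F1 (oxygen bridging C8a and C6, acetyl on C5, bridgehead configuration undefined) | CC(=O)OC[C@H](C)CCC[C@H](COC(C)=O)[C@@H]1CC[C@@H](C)C2=C(C(C)=O)C3C=CC12O3
F3 | step 16 | (2R,6S)-6-[(1S,4R)-5-acetyl-6-hydroxy-4-methyl-1,2,3,4-tetrahydronaphthalen-1-yl]-2-methylheptane-1,7-diyl diacetate | CC(=O)OC[C@H](C)CCC[C@H](COC(C)=O)[C@@H]1CC[C@@H](C)c2c1ccc(O)c2C(C)=O
F4 | step 16 | (2R,6S)-6-[(1S,4R)-5-acetoxy-6-hydroxy-4-methyl-1,2,3,4-tetrahydronaphthalen-1-yl]-2-methylheptane-1,7-diyl diacetate | CC(=O)OC[C@H](C)CCC[C@H](COC(C)=O)[C@@H]1CC[C@@H](C)c2c1ccc(O)c2OC(C)=O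
F5 | step 19 | (2R,6S)-6-[(1S,4R)-5,6-diacetoxy-7-formyl-4-methyl-1,2,3,4-tetrahydronaphthalen-1-yl]-2-methylheptane-1,7-diyl diacetate | CC(=O)OC[C@H](C)CCC[C@H](COC(C)=O)[C@@H]1CC[C@@H](C)c2c1cc(C=O)c(OC(C)=O)c2OC(C)=O
F6 | step 19 | (5R,8S)-3,4-diacetoxy-8-[(2S,6R)-1,7-diacetoxy-6-methylheptan-2-yl]-5-methyl-5,6,7,8-tetrahydronaphthalene-2-carboxylic acid | CC(=O)OC[C@H](C)CCC[C@H](COC(C)=O)[C@@H]1CC[C@@H](C)c2c1cc(C(=O)O)c(OC(C)=O)c2OC(C)=O
F7 | step 12 | (2R,5S,6S,10R)-11-(tert-butyldimethylsilyloxy)-6-[(tert-butyldimethylsilyloxy)methyl]-5-(furan-2-yl)-2,10-dimethylundecan-1-ol | CC(C)(C)[Si](C)(C)OC[C@H](C)CCC[C@H](CO[Si](C)(C)C(C)(C)C)[C@@H](c1ccco1)CC[C@@H](C)CO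
F0 | step 18 | none | none
F0 | step 8 | none | none
A1 | alternative 1 | (1S,4R)-1-[(2S,6R)-1,7-bis(tert-butyldimethylsilyloxy)-6-methylheptan-2-yl]-5,6-dimethoxy-4-methyl-1,4-dihydronaphthalene | CC(C)(C)[Si](C)(C)OC[C@H](C)CCC[C@H](CO[Si](C)(C)C(C)(C)C)[C@@H]1C=C[C@@H](C)c2c1ccc(OC)c2OC
A2 | alternative 1 | 1-[(2S,6R)-1,7-bis(tert-butyldimethylsilyloxy)-6-methylheptan-2-yl]-6,7-dimethoxy-5-methyl-1,2,4,5-tetrahydro-3-benzothiepine 3,3-dioxide (ring carbons 1 and 5 configured as C1 and C4 of the target) | CC(C)(C)[Si](C)(C)OC[C@H](C)CCC[C@H](CO[Si](C)(C)C(C)(C)C)[C@@H]1CS(=O)(=O)C[C@@H](C)c2c1ccc(OC)c2OC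
A3 | alternative 2 | benzyl (5R,8S)-4-acetoxy-8-[(2S,6R)-1,7-diacetoxy-6-methylheptan-2-yl]-5-methyl-5,6,7,8-tetrahydronaphthalene-2-carboxylate | CC(=O)OC[C@H](C)CCC[C@H](COC(C)=O)[C@@H]1CC[C@@H](C)c2c1cc(C(=O)OCc1ccccc1)cc2OC(C)=O
A4 | alternative 2 | (3E)-3-[(benzyloxy)carbonyl]-4-[(3R,6S)-6-[(2S,6R)-1,7-dihydroxy-6-methylheptan-2-yl]-3-methylcyclohex-1-en-1-yl]but-3-enoic acid | OC[C@H](C)CCC[C@H](CO)[C@@H]1CC[C@@H](C)C=C1/C=C(\CC(=O)O)C(=O)OCc1ccccc1
A5 | alternative 3 | (1S,4R)-1-[(2S,6R)-1,7-bis(tert-butyldimethylsilyloxy)-6-methylheptan-2-yl]-5,6-dimethoxy-4-methyl-1,2,3,4-tetrahydronaphthalene | CC(C)(C)[Si](C)(C)OC[C@H](C)CCC[C@H](CO[Si](C)(C)C(C)(C)C)[C@@H]1CC[C@@H](C)c2c1ccc(OC)c2OC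
A6 | alternative 3 | 1-[(3S,4S,8R)-1-bromo-9-(tert-butyldimethylsilyloxy)-4-[(tert-butyldimethylsilyloxy)methyl]-8-methylnonan-3-yl]-2-ethenyl-3,4-dimethoxybenzene | CC(C)(C)[Si](C)(C)OC[C@H](C)CCC[C@H](CO[Si](C)(C)C(C)(C)C)[C@H](CCBr)c1ccc(OC)c(OC)c1C=C
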